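If J stops rising while Q still stands at 85.3 % in the noon run, the balance to write is that of L.

| flask | Q | L | remark | time |
|---|---|---|---|---|
| noon | 0.24 M | 1 equiv (in portions, 2) | run made earlier; portions every 1.5 min |  |
| flask | 0.48 M | 1.00 equiv (in portions, 2) | the portions of L follow each other after 1.5 min, the first at the start | 40 h |

noon run (percent of the Q charged)

| time / h | Q / % | J / % |
|---|---|---|
| 0.417 | 92.5 | 3.8 |
| 1.33 | 86.6 | 7.6 |
| 2.50 | 85.5 | 8.0 |
| 3.00 | 85.7 | 8.1 |
| 5.00 | 85.3 | 8.0 |
| 6.00 | 85.6 | 8.3 |
| 8.00 | 85.2 | 7.8 |

(each reading ± 0.3 percentage points)

- J is meant together with its X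
- solid, in amounts per volume of the solution: Q, X
- candidate steps: Q <-> E; E + L -> J; X <-> J; L -> G
- at the start none of Q is in solution
- what has only dissolved of Q counts as not reacted
- the reaction counts as stopped when no species that holds the Q changes by six tenths of a point or more over the second half of the time

- the state of affairs at 40 h: stopped, and by what, or still going (for what has run out or reacted, a solid counts together with what of it has only dissolved) (L has run out first / it is still moving / all of Q has reacted)
- part of the Q that has turned into other species by 40 h (what has only dissolved does not count)
- the J standing at 40 h, as a percentage of the Q charged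

In the noon run J reads 8.0 % at 2.50 h and 7.8 % at 8.00 h, with a scatter of 0.3 percentage points. So the noon flask has stopped, but its Q still reads 85.2 %. The suspect is L, which acts as the limiting reagent. Each J takes one L, so the balance of L reads: charged equals what is left plus what is taken into J plus what is lost to G.

The L share, the J formed per L charged, reads 8.00 % in the noon run. If that run kept no L, 92.0 % of its L went to G. The noon gap of 6.70 % between Q and J is read as E. E has only dissolved, so conversion counts J and not E.

The new flask holds twice the Q, with c_Q at 0.48 M, and the same 1.00 equiv of L in 2 portions 1.5 min apart. The reckoning here holds the L share at its noon reading and closes the balance of L as at noon, so the new flask should stop with J at 8.00 % of the Q charged.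

The forecast names the outcome L has run out first, with J at 8 % (range 6 % to 9.5 %) and conversion at 8 %: “L runs out within a few hours.”

The outcome for the new flask is L has run out first, with J at 6.92 % and conversion at 6.92 %.

Q ⇌ E, rate k1*(cs1 - [E]) while solid is left; crystals form when [E] > cs1 (solubility = 16.0 mM, k = 0.0789 min⁻¹); E + L → J (k = 0.337 L mol⁻¹ min⁻¹); X ⇌ J, rate k3*(cs3 - [J]) while solid is left; crystals form when [J] > cs3 (solubility = 5.80 mM, k = 1.16 min⁻¹); L → G (k = 0.0332 min⁻¹) At 40.0 h its L stands at 0 % of the charge and its G at 0.447 M. Its L share is 6.92 %, lower than the noon reading of 8.00 %. Carried to a neighbour flask with 2.50 equiv of L, 6.92 % gives J at 17.3 %. But that neighbour stands at J 12.1 % with L at 0 %, an L share of 4.84 %.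

The earlier runs and the new flask were generated by integration from invented constants; noise was put on by code.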